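**Retrosynthetic overview**

1. Feature: C10 and C4 each carry a methyl group and are joined by the unfunctionalised C1–C2–C3 chain. The ten-membered ring therefore divides into a 2-methylcyclohex-2-enone (C9=O, C10=C5, C6–C8, from (R)-carvone) and 1-methylcyclobutene (C1=C4, C2, C3).
2. Key disconnection: C10–C1 and C5–C4 by enone–cyclobutene [2+2] photocycloaddition. The ten-membered ring appears when the bicyclo[2.2.0]hexane opens thermally at C1–C4 and C5–C10 to the germacra-1(10),4-dien-9-one.
3. After ring opening: conjugate reduction sets C10. The 4E alkene is epoxidised under direction of the free C6 hydroxyl and opened by water at C4 (net anti addition). The C7 hydroxyisopropyl group is dehydrated, oxidised at C12 and closed onto O6 as the α-methylene lactone. C5 esterification and C8 desilylation finish the route.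
4. Ring order: cyclohexenone (chiral pool), then cyclobutane C10–C1–C4–C5 completing the bicyclo[2.2.0]hexane (step 8), then the ten-membered carbocycle (step 9), the epoxide (step 14) and the γ-lactone (step 16).
5. Silyl groups of graded lability: TMS on O11 (removed first), TBS on O6, TBDPS on O8 (removed last).

Key step: step 8

Numbering: locants C1–C15 are those of the target's germacrane skeleton (C14 = CH3 on C10, C15 = CH3 on C4, C11–C13 = the C7 side chain) and are used for every intermediate, including the six-membered precursors.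

Remark 1 (assumption): the cis-anti-cis photoadduct is taken to open through the chair cyclohexane-1,4-diyl that keeps C6 equatorial and C9 axial, which gives the (1(10)Z,4E)-dienone; only the 4E geometry is used later, since the C1=C10 geometry is erased in step 10.

Remark 2 (assumption): C10 is α to the C9 ketone and is taken to prefer the 10S configuration of the target at equilibrium.

**Route**

Step 1
Reactants: 1 (R)-carvone
Product: 2 (5R)-5-(2-hydroxypropan-2-yl)-2-methylcyclohex-2-en-1-one
Conditions: 50% aq. H2SO4, 0 °C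
Reagents that add atoms: water, O
Why: Acid-catalysed Markovnikov hydration of the isopropenyl group through the tertiary cation, the protonated enone being inert at 0 °C; this masks the alkene that would otherwise add intramolecularly to the excited enone in step 8, and the C7 centre of (R)-carvone is carried over unchanged.

Step 2
Reactants: 2 hydroxy enone
Product: 3 trimethylsilyl ether of 2
Conditions: N-(trimethylsilyl)imidazole, CH2Cl2, rt
Reagents that add atoms: N-(trimethylsilyl)imidazole, C[Si](C)(C)n1ccnc1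
Why: Silyl transfer from the N-silylimidazole silylates even a tertiary alcohol without enolising the ketone, so the hydroxyl cannot add to the enone or consume the bases used next.

Step 3
Reactants: 3 silyl ether
Product: 4 (5R,6S)-6-hydroxy-2-methyl-5-[2-(trimethylsilyloxy)propan-2-yl]cyclohex-2-en-1-one (8-OH trans to the C7 side chain)
Conditions: NaN(SiMe3)2, THF, −78 °C; then 3-phenyl-2-(phenylsulfonyl)oxaziridine, −78 °C; aq. NH4Cl
Reagents that add atoms: 3-phenyl-2-(phenylsulfonyl)oxaziridine, O=S(=O)(c1ccccc1)N1OC1c1ccccc1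
Why: Kinetic deprotonation at the α′-carbon C8 gives the cross-conjugated sodium dienolate, which is hydroxylated by the N-sulfonyloxaziridine (Davis enolate oxidation) on the face opposite the bulky C7 side chain, so the 8-OH is trans to it (8S).

Step 4
Reactants: 4 α′-hydroxy enone
Product: 5 8-O-TBDPS ether of 4
Conditions: TBDPSCl, imidazole, DMAP (cat.), DMF, rt
Reagents that add atoms: tert-butyl(chloro)diphenylsilane, CC(C)(C)[Si](Cl)(c1ccccc1)c1ccccc1
Why: Imidazole-mediated silylation of the only free hydroxyl; the bulky, acid-stable TBDPS group is the one meant to survive to the last step and it also shields C8–H in step 5.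

Step 5
Reactants: 5 TBDPS ether
Product: 7 (4S,5R,6S)-γ-hydroxy enone (6-OH and 8-OTBDPS both trans to the C7 side chain), via dienol silyl ether 6 (not isolated)
Conditions: TMSOTf, Et3N, CH2Cl2, 0 °C; then mCPBA, NaHCO3, CH2Cl2, −20 °C; aq. Na2S2O3
Reagents that add atoms: mCPBA, OOC(=O)c1cccc(Cl)c1; trimethylsilyl triflate, C[Si](C)(C)OS(=O)(=O)C(F)(F)F (its silyl group is kept only in 6)
Why: Soft enolisation (silyl triflate/amine) removes a γ-hydrogen at C6 because the α′ hydrogen at C8 is tertiary and buried beside the TBDPS ether, giving the linear 1-silyloxy-1,3-diene 6; the peracid then attacks its terminal carbon C6 (vinylogous Rubottom oxidation) from the face opposite the adjacent C7 side chain and collapse of the adduct returns the enone, so the 6-OH is trans to the side chain.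

Step 6
Reactants: 7 γ-hydroxy enone
Product: 8 (4S,5R,6S)-4-(tert-butyldimethylsilyloxy)-6-(tert-butyldiphenylsilyloxy)-2-methyl-5-[2-(trimethylsilyloxy)propan-2-yl]cyclohex-2-en-1-one
Conditions: TBSOTf, 2,6-lutidine, CH2Cl2, −78 °C
Reagents that add atoms: tert-butyldimethylsilyl triflate, CC(C)(C)[Si](C)(C)OS(=O)(=O)C(F)(F)F
Why: Silyl triflate/2,6-lutidine silylation of the hindered secondary allylic alcohol at low temperature; TBS lies between TMS and TBDPS in lability, which is what steps 11, 13 and 19 rely on.

Step 7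
Reactants: 9 methylenecyclobutane
Product: 10 1-methylcyclobutene
Conditions: KOtBu (cat.), DMSO, 60 °C; fractional distillation
Reagents that add atoms: none
Why: Base-catalysed prototropic shift through the allyl anion moves the exocyclic double bond into the ring, the trisubstituted endocyclic alkene being favoured at equilibrium, and the lower-boiling 10 is distilled from the mixture.

Step 8
Reactants: 8 enone; 10 1-methylcyclobutene
Product: 11 cis-anti-cis tricyclic ketone (cyclohexanone C5–C10 fused at C5–C10 to cyclobutane C10–C1–C4–C5, which is fused at C1–C4 to cyclobutane C1–C2–C3–C4)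
Conditions: hν (350 nm, Pyrex, uranium-glass filter), 10 (10 equiv), CH2Cl2, −40 °C
Reagents that add atoms: none
Why: Irradiation into the n,π* band gives the enone triplet, which adds to the strained, electron-rich alkene 10 through a 1,4-biradical that closes after spin inversion; the closest known reaction type is the [2+2] photocycloaddition of cyclohex-2-enones to cyclobutenes, which gives tricyclo[4.4.0.0(2,5)]decanones. The new cyclobutane C10–C1–C4–C5 closes by this intermolecular [2+2] addition (bonds C5–C4 and C10–C1), and together with the cyclobutene-derived ring C1–C2–C3–C4 it forms the second fused four-membered ring system, a bicyclo[2.2.0]hexane on the cyclohexanone. The C10/C5 fusion should be cis because the biradical closes to the less strained cis-bicyclo[4.2.0]octanone, the C1/C4 fusion is cis because a trans-bicyclo[2.2.0]hexane cannot form, and the outer rings lie anti for steric reasons, with addition to the enone face opposite the 6-OTBS group. The step needs head-to-tail regiochemistry (methyl-bearing C4 to the β-carbon C5): this is the normal orientation for a donor alkene and it is reinforced here because the alternative would join the two quaternary carbons C10 and C4. Either enone face gives an adduct that leads to the same 12, since all four new centres are destroyed in step 9.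

Step 9
Reactants: 11 tricyclic ketone
Product: 12 (1(10)Z,4E)-6-TBSO-8-TBDPSO-11-TMSO-germacra-1(10),4-dien-9-one
Conditions: PhMe (0.01 M, degassed), sealed base-washed tube, 200 °C
Reagents that add atoms: none
Why: Thermal homolysis of the strained central C1–C4 bond gives a cyclohexane-1,4-diyl that fragments at C5–C10 (formal retro-[2+2], the known photo-thermal metathesis of enone–cyclobutene adducts), cleavage of C5–C10 and not C2–C3 being favoured because it conjugates C1=C10 with the C9 ketone; the chair diyl with C6 equatorial and C9 axial leads to the 4E and 1(10)Z alkenes, and C6–C8 are untouched.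

Step 10
Reactants: 12 dienone
Product: 13 (4E,10S)-6-TBSO-8-TBDPSO-11-TMSO-germacr-4-en-9-one
Conditions: [(Ph3P)CuH]6, PhH, H2O (2 equiv), rt; then DBU (cat.), CH2Cl2, rt
Reagents that add atoms: none
Why: Conjugate reduction by [(Ph3P)CuH]6 delivers hydride to C1 and leaves the isolated C4=C5 alkene, the carbonyl group and the silyl ethers alone; C10 is created when water protonates the copper enolate from the outer face of the ring and, being α to C9, is then brought to the more stable 10S arrangement by brief amine-base equilibration (remark 2).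

Step 11
Reactants: 13 ketone
Product: 14 (4E,10S)-6-TBSO-8-TBDPSO-11-hydroxygermacr-4-en-9-one
Conditions: HCl (0.1 M aq., cat.), THF, 0 °C
Reagents that add atoms: none
Why: A tertiary trimethylsilyl ether is hydrolysed by dilute acid far faster than secondary TBS or TBDPS ethers, so only O11 is unmasked (selective silyl ether hydrolysis).

Step 12
Reactants: 14 tertiary alcohol
Product: 15 (4E,10S)-6-TBSO-8-TBDPSO-germacra-4,11(13)-dien-9-one
Conditions: Burgess reagent (MeO2CN−SO2N+Et3), PhH, 50 °C
Reagents that add atoms: none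
Why: The Burgess reagent converts the tertiary alcohol into a sulfamate that undergoes syn elimination; loss of a methyl hydrogen to give the isopropenyl group should win over loss of H7, a single hydrogen flanked by two silyloxy-bearing carbons whose removal would give a strained tetrasubstituted alkene, and the C11 oxygen is removed before the epoxide is made so that it cannot open it.

Step 13
Reactants: 15 isopropenyl ketone
Product: 16 (4E,10S)-6-hydroxy-8-TBDPSO-germacra-4,11(13)-dien-9-one
Conditions: HF·pyridine, pyridine, THF, 0 °C to rt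
Reagents that add atoms: none
Why: Buffered HF·pyridine cleaves the secondary TBS ether while the more acid-stable TBDPS ether at O8 stays (selective desilylation), freeing the C6 hydroxyl that directs step 14 and later becomes the lactone oxygen.

Step 14
Reactants: 16 allylic alcohol
Product: 17 (10S)-trans-4,5-epoxy-6-hydroxy-8-TBDPSO-germacr-11(13)-en-9-one
Conditions: VO(acac)2 (cat.), tBuOOH, CH2Cl2, 0 °C
Reagents that add atoms: tert-butyl hydroperoxide, CC(C)(C)OO
Why: Hydroxyl-directed epoxidation with VO(acac)2/tBuOOH acts on the allylic C4=C5 bond and not on the homoallylic isopropenyl group; in the conformer that avoids allylic 1,3-strain (H6 eclipsing the C4 methyl) O6 lies on the outer face of the E alkene, so oxygen is delivered to that face and the trans-epoxide has C5–O in the configuration of the target (threo to C6–O), with C4–O still to be inverted.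

Step 15
Reactants: 17 epoxy alcohol
Product: 18 (10S)-trans-4,5-epoxy-6,12-dihydroxy-8-TBDPSO-germacr-11(13)-en-9-one
Conditions: SeO2 (cat.), tBuOOH, CH2Cl2, rt
Reagents that add atoms: tert-butyl hydroperoxide, CC(C)(C)OO (oxygen atom passed on through SeO2, O=[Se]=O)
Why: Allylic oxidation by SeO2 (ene reaction then [2,3]-sigmatropic shift, Riley oxidation) takes place at the methyl group of the 1,1-disubstituted alkene in preference to the hindered methine C7–H, and with C4=C5 already epoxidised this is the only alkene left.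

Step 16
Reactants: 18 epoxy diol
Product: 20 (10S)-trans-4,5-epoxy-8-TBDPSO-9-oxogermacr-11(13)-en-12,6-olide, via lactol 19 (not isolated)
Conditions: TEMPO (cat.), PhI(OAc)2, CH2Cl2, rt
Reagents that add atoms: none
Why: Oxoammonium oxidation converts the primary allylic alcohol into the enal, which closes onto the neighbouring C6 hydroxyl as the five-membered lactol 19 and is oxidised again to the α-methylene-γ-lactone (oxidative lactonisation of a 1,4-diol); the lactone is trans-fused because O6 and C11 are trans on C6–C7.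

Step 17
Reactants: 20 epoxy lactone
Product: 21 (4R,5S,10S)-4,5-dihydroxy-8-TBDPSO-9-oxogermacr-11(13)-en-12,6-olide
Conditions: HClO4 (cat.), THF/H2O, 0 °C
Reagents that add atoms: water, O
Why: Acid-catalysed epoxide hydrolysis in which water attacks the tertiary carbon C4 with inversion (borderline SN2), C5 being deactivated by the acyloxy-bearing C6, so that epoxidation plus opening amount to anti addition to the E alkene and give the 4R tertiary alcohol beside the retained 5S centre.

Step 18
Reactants: 21 diol lactone; 22 (R)-2-methylbutanoic acid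
Product: 23 5-O-[(2R)-2-methylbutanoyl] derivative of 21
Conditions: EDC·HCl, DMAP, CH2Cl2, 0 °C to rt
Reagents that add atoms: none
Why: Carbodiimide/DMAP esterification (Steglich) of the only secondary hydroxyl, the tertiary C4 hydroxyl being unreactive and O8 still silylated; the mild conditions keep the α-stereocentre of the acid.

Step 19
Reactants: 23 silylated ester
Product: 24 target, (4R,5S,6R,7S,8S,10S)-4,8-dihydroxy-5-[(2R)-2-methylbutanoyloxy]-9-oxogermacr-11(13)-en-12,6-olide
Conditions: HF·pyridine, THF, 0 °C to rt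
Reagents that add atoms: none
Why: Fluoride-mediated cleavage of the last silyl ether under mildly acidic conditions that leave the ester, the α-methylene lactone and the α-ketol untouched (desilylation).

**Compound list**

1 | (R)-carvone, (5R)-2-methyl-5-(prop-1-en-2-yl)cyclohex-2-en-1-one | CC1=CC[C@H](CC1=O)C(C)=C | starting material
2 | (5R)-5-(2-hydroxypropan-2-yl)-2-methylcyclohex-2-en-1-one | CC1=CC[C@H](CC1=O)C(C)(C)O | intermediate
3 | (5R)-2-methyl-5-[2-(trimethylsilyloxy)propan-2-yl]cyclohex-2-en-1-one | CC1=CC[C@H](CC1=O)C(C)(C)O[Si](C)(C)C | intermediate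
4 | (5R,6S)-6-hydroxy-2-methyl-5-[2-(trimethylsilyloxy)propan-2-yl]cyclohex-2-en-1-one (5,6-trans) | CC1=CC[C@@H](C(C)(C)O[Si](C)(C)C)[C@H](O)C1=O | intermediate
5 | (5R,6S)-6-(tert-butyldiphenylsilyloxy)-2-methyl-5-[2-(trimethylsilyloxy)propan-2-yl]cyclohex-2-en-1-one | CC1=CC[C@@H](C(C)(C)O[Si](C)(C)C)[C@H](O[Si](c2ccccc2)(c2ccccc2)C(C)(C)C)C1=O | intermediate
6 | linear dienol trimethylsilyl ether of 5 (C9(OTMS)=C10–C5=C6), not isolated | CC1=C(O[Si](C)(C)C)[C@@H](O[Si](c2ccccc2)(c2ccccc2)C(C)(C)C)[C@H](C(C)(C)O[Si](C)(C)C)C=C1 | intermediate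
7 | (4S,5R,6S)-6-(tert-butyldiphenylsilyloxy)-4-hydroxy-2-methyl-5-[2-(trimethylsilyloxy)propan-2-yl]cyclohex-2-en-1-one | CC1=C[C@H](O)[C@@H](C(C)(C)O[Si](C)(C)C)[C@H](O[Si](c2ccccc2)(c2ccccc2)C(C)(C)C)C1=O | intermediate
8 | (4S,5R,6S)-4-(tert-butyldimethylsilyloxy)-6-(tert-butyldiphenylsilyloxy)-2-methyl-5-[2-(trimethylsilyloxy)propan-2-yl]cyclohex-2-en-1-one (photo precursor) | CC1=C[C@H](O[Si](C)(C)C(C)(C)C)[C@@H](C(C)(C)O[Si](C)(C)C)[C@H](O[Si](c2ccccc2)(c2ccccc2)C(C)(C)C)C1=O | intermediate
9 | methylenecyclobutane | C=C1CCC1 | starting material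
10 | 1-methylcyclobutene | CC1=CCC1 | intermediate
11 | cis-anti-cis tricyclic photoadduct (bonds C10–C1 and C5–C4; cyclobutane anti to 6-OTBS; C6, C7, C8 as in 8) | O=C1[C@@]2(C)[C@@H]3CC[C@]3(C)[C@H]2[C@H](O[Si](C)(C)C(C)(C)C)[C@@H](C(C)(C)O[Si](C)(C)C)[C@@H]1O[Si](c4ccccc4)(c4ccccc4)C(C)(C)C | intermediate
12 | (1(10)Z,4E)-6-TBSO-8-TBDPSO-11-TMSO-germacra-1(10),4-dien-9-one | C/C1=C/CC/C(C)=C/[C@H](O[Si](C)(C)C(C)(C)C)[C@@H](C(C)(C)O[Si](C)(C)C)[C@H](O[Si](c2ccccc2)(c2ccccc2)C(C)(C)C)C1=O | intermediate
13 | (4E,10S)-6-TBSO-8-TBDPSO-11-TMSO-germacr-4-en-9-one | C[C@H]1CCC/C(C)=C/[C@H](O[Si](C)(C)C(C)(C)C)[C@@H](C(C)(C)O[Si](C)(C)C)[C@H](O[Si](c2ccccc2)(c2ccccc2)C(C)(C)C)C1=O | intermediate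
14 | (4E,10S)-6-TBSO-8-TBDPSO-11-hydroxygermacr-4-en-9-one | C[C@H]1CCC/C(C)=C/[C@H](O[Si](C)(C)C(C)(C)C)[C@@H](C(C)(C)O)[C@H](O[Si](c2ccccc2)(c2ccccc2)C(C)(C)C)C1=O | intermediate
15 | (4E,10S)-6-TBSO-8-TBDPSO-germacra-4,11(13)-dien-9-one | C[C@H]1CCC/C(C)=C/[C@H](O[Si](C)(C)C(C)(C)C)[C@@H](C(C)=C)[C@H](O[Si](c2ccccc2)(c2ccccc2)C(C)(C)C)C1=O | intermediate
16 | (4E,10S)-6-hydroxy-8-TBDPSO-germacra-4,11(13)-dien-9-one | C[C@H]1CCC/C(C)=C/[C@H](O)[C@@H](C(C)=C)[C@H](O[Si](c2ccccc2)(c2ccccc2)C(C)(C)C)C1=O | intermediate
17 | (10S)-trans-4,5-epoxy-6-hydroxy-8-TBDPSO-germacr-11(13)-en-9-one | C[C@H]1CCC[C@]2(C)O[C@H]2[C@H](O)[C@@H](C(C)=C)[C@H](O[Si](c3ccccc3)(c3ccccc3)C(C)(C)C)C1=O | intermediate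
18 | (10S)-trans-4,5-epoxy-6,12-dihydroxy-8-TBDPSO-germacr-11(13)-en-9-one | C[C@H]1CCC[C@]2(C)O[C@H]2[C@H](O)[C@@H](C(=C)CO)[C@H](O[Si](c3ccccc3)(c3ccccc3)C(C)(C)C)C1=O | intermediate
19 | 12,6-lactol of the enal from 18 (anomers), not isolated | C[C@H]1CCC[C@]2(C)O[C@H]2[C@@H]3OC(O)C(=C)[C@H]3[C@H](O[Si](c4ccccc4)(c4ccccc4)C(C)(C)C)C1=O | intermediate
20 | (10S)-trans-4,5-epoxy-8-TBDPSO-9-oxogermacr-11(13)-en-12,6-olide | C[C@H]1CCC[C@]2(C)O[C@H]2[C@@H]3OC(=O)C(=C)[C@H]3[C@H](O[Si](c4ccccc4)(c4ccccc4)C(C)(C)C)C1=O | intermediate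
21 | (4R,5S,10S)-4,5-dihydroxy-8-TBDPSO-9-oxogermacr-11(13)-en-12,6-olide | C[C@H]1CCC[C@@](C)(O)[C@@H](O)[C@@H]2OC(=O)C(=C)[C@H]2[C@H](O[Si](c3ccccc3)(c3ccccc3)C(C)(C)C)C1=O | intermediate
22 | (R)-2-methylbutanoic acid | CC[C@@H](C)C(=O)O | starting material
23 | (4R,5S,10S)-4-hydroxy-5-[(2R)-2-methylbutanoyloxy]-8-TBDPSO-9-oxogermacr-11(13)-en-12,6-olide | C[C@H]1CCC[C@@](C)(O)[C@@H](OC(=O)[C@H](C)CC)[C@@H]2OC(=O)C(=C)[C@H]2[C@H](O[Si](c3ccccc3)(c3ccccc3)C(C)(C)C)C1=O | intermediate
24 | CNP0339940.1, (4R,5S,6R,7S,8S,10S)-4,8-dihydroxy-5-[(2R)-2-methylbutanoyloxy]-9-oxogermacr-11(13)-en-12,6-olide | C=C1C(=O)O[C@@H]2[C@@H]1[C@H](O)C(=O)[C@@H](C)CCC[C@@](C)(O)[C@H]2OC(=O)[C@H](C)CC | target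

**Step count**

Total: 19 steps. Longest linear sequence: 18 steps (steps 1–6 and 8–19, from (R)-carvone); step 7 is a one-step side branch.

**Steps most likely to fail**

1. Step 8 (photocycloaddition). What may go wrong: competing head-to-head addition, closure of the biradical to trans-fused adducts, or slow addition because the 6-silyloxy group crowds the reacting carbon C5. The fallback reshapes the chromophore; it sets out from 7 and comes back at 11.
 - Alcohol 7 is oxidised with Dess–Martin periodinane to the ene-dione F1, in which C5 is no longer flanked by a silyloxy carbon.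
 - Irradiation of the ene-dione F1 with 10 (ene-dione [2+2] photocycloaddition) should give the tricyclic 6,9-dione F2, the orientation now being set by sterics alone (methyl-bearing C4 to the hydrogen-bearing C5).
 - Dilute HCl in THF removes the tertiary silyl group to give the β-hydroxy ketone F3.
 - Me4NBH(OAc)3 in AcOH/MeCN at −20 °C (hydroxyl-directed Evans–Saksena reduction) reduces only the C6 carbonyl, which is β to the C11 hydroxyl, and delivers hydride from the side-chain face, so the diol F4 has O6 trans to the side chain.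
 - One-pot silylation of the diol F4 (TBSOTf on the secondary hydroxyl at −78 °C, then TMSOTf on the tertiary one, 2,6-lutidine) returns 11, or its diastereomer at the four cyclobutane carbons, which gives the same 12.

2. Step 9 (thermal ring opening). What may go wrong: opening through the other chair diyl (C6 axial), so that C4=C5 is formed with Z geometry, for which epoxidation and anti opening would give the wrong C4/C5 pair. The fallback replaces the anti dioxygenation by a syn one; it sets out from 11 and comes back at 21.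
 - The (1(10)E,4Z)-dienone F5 is taken through the operations of steps 10–13: conjugate reduction to the 4Z ketone F6, hydrolysis of the trimethylsilyl ether to the 4Z tertiary alcohol F7, Burgess dehydration to the 4Z isopropenyl ketone F8, and HF·pyridine to the 4Z allylic alcohol F9.
 - Hydrogen-bond-directed syn dihydroxylation of the 4Z allylic alcohol F9 with OsO4·TMEDA (CH2Cl2, −78 °C) adds both oxygens on the face of the C6 hydroxyl and leaves the isopropenyl group, giving the 4,5,6-triol F10 with the C4 and C5 configuration of the target.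
 - SeO2/tBuOOH gives the 4,5,6,12-tetraol F11.
 - TEMPO/PhI(OAc)2 closes the five-membered lactol onto O6 and oxidises it to 21.

3. Step 10 (conjugate reduction, C10). What may go wrong: protonation and equilibration favouring the 10R epimer, or epimerisation at C8 during the base treatment. The fallback sets C10 under kinetic control without base; it sets out from 12 and comes back at 13.
 - 1,4-Hydrosilylation of 12 with Et3SiH and RhCl(PPh3)3 (cat.) in PhH gives the triethylsilyl enol ether F12.
 - The triethylsilyl enol ether F12 is cleaved at −78 °C with Bu4NF/AcOH, so that the enolate is protonated irreversibly at C10 by a proton source whose size can be varied, giving 13.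

**Further compounds**

F1 | step 8 | ene-dione from 7: 2-methylcyclohex-2-ene-1,4-dione with 5-C(CH3)2OTMS and 6-OTBDPS (trans) | CC1=CC(=O)[C@@H](C(C)(C)O[Si](C)(C)C)[C@H](O[Si](c2ccccc2)(c2ccccc2)C(C)(C)C)C1=O
F2 | step 8 | cis-anti-cis tricyclic 6,9-dione photoadduct | O=C1[C@@]2(C)[C@@H]3CC[C@]3(C)[C@H]2C(=O)[C@@H](C(C)(C)O[Si](C)(C)C)[C@@H]1O[Si](c4ccccc4)(c4ccccc4)C(C)(C)C
F3 | step 8 | 11-hydroxy tricyclic 6,9-dione | O=C1[C@@]2(C)[C@@H]3CC[C@]3(C)[C@H]2C(=O)[C@@H](C(C)(C)O)[C@@H]1O[Si](c4ccccc4)(c4ccccc4)C(C)(C)C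
F4 | step 8 | 6,11-dihydroxy tricyclic 9-ketone (O6 trans to the side chain) | O=C1[C@@]2(C)[C@@H]3CC[C@]3(C)[C@H]2[C@H](O)[C@@H](C(C)(C)O)[C@@H]1O[Si](c4ccccc4)(c4ccccc4)C(C)(C)C
F5 | step 9 | (1(10)E,4Z)-isomer of 12 | C/C1=C\CC/C(C)=C\[C@H](O[Si](C)(C)C(C)(C)C)[C@@H](C(C)(C)O[Si](C)(C)C)[C@H](O[Si](c2ccccc2)(c2ccccc2)C(C)(C)C)C1=O
F6 | step 9 | (4Z)-isomer of 13 | C[C@H]1CCC/C(C)=C\[C@H](O[Si](C)(C)C(C)(C)C)[C@@H](C(C)(C)O[Si](C)(C)C)[C@H](O[Si](c2ccccc2)(c2ccccc2)C(C)(C)C)C1=O
F7 | step 9 | (4Z)-isomer of 14 | C[C@H]1CCC/C(C)=C\[C@H](O[Si](C)(C)C(C)(C)C)[C@@H](C(C)(C)O)[C@H](O[Si](c2ccccc2)(c2ccccc2)C(C)(C)C)C1=O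
F8 | step 9 | (4Z)-isomer of 15 | C[C@H]1CCC/C(C)=C\[C@H](O[Si](C)(C)C(C)(C)C)[C@@H](C(C)=C)[C@H](O[Si](c2ccccc2)(c2ccccc2)C(C)(C)C)C1=O
F9 | step 9 | (4Z)-isomer of 16 | C[C@H]1CCC/C(C)=C\[C@H](O)[C@@H](C(C)=C)[C@H](O[Si](c2ccccc2)(c2ccccc2)C(C)(C)C)C1=O
F10 | step 9 | (4R,5S,10S)-4,5,6-trihydroxy-8-TBDPSO-germacr-11(13)-en-9-one | C[C@H]1CCC[C@@](C)(O)[C@@H](O)[C@H](O)[C@@H](C(C)=C)[C@H](O[Si](c2ccccc2)(c2ccccc2)C(C)(C)C)C1=O
F11 | step 9 | (4R,5S,10S)-4,5,6,12-tetrahydroxy-8-TBDPSO-germacr-11(13)-en-9-one | C[C@H]1CCC[C@@](C)(O)[C@@H](O)[C@H](O)[C@@H](C(=C)CO)[C@H](O[Si](c2ccccc2)(c2ccccc2)C(C)(C)C)C1=O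
F12 | step 10 | 9-triethylsilyl enol ether (C9=C10) of 13 | CC1=C(O[Si](CC)(CC)CC)[C@@H](O[Si](c2ccccc2)(c2ccccc2)C(C)(C)C)[C@H](C(C)(C)O[Si](C)(C)C)[C@@H](O[Si](C)(C)C(C)(C)C)/C=C(C)/CCC1
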